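Count laps. Starting material turns to product over a free catalyst under held gas, and the question is how much product each flask holds after 15 min.

| flask | starting material | gas | free catalyst | temperature | remark | time |
|---|---|---|---|---|---|---|
| cedar | 10 mM | 1.4 mM (held) | 21 mol% | 21 °C | run made earlier |  |
| elm | 10 mM | 1.4 mM (held) | 33 mol% | 46 °C | run made earlier |  |
| larch | 20 mM | 1.4 mM (held) | 15 mol% | 21 °C | run made earlier |  |
| Monday's | 10 mM | 1.4 mM (held) | 15 mol% | 10 °C |  | 15 min |
| Saturday's | 10 mM | 1.4 mM (held) | 15 mol% | 40 °C |  | 15 min |
| Wednesday's | 10 mM | 1.4 mM (held) | 15 mol% | 55 °C |  | 15 min |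
| Tuesday's | 10 mM | 1.4 mM (held) | 15 mol% | 25 °C |  | 15 min |

cedar run (percent of the starting material charged)

| time / min | product / % | starting material / % |
|---|---|---|
| 0.667 | 0.1 | 93.6 |
| 1.33 | 0 | 91.9 |
| 2.00 | 0 | 88.4 |
| 4.00 | 0.3 | 83.9 |
| 8.00 | 5.6 | 76.3 |

elm run (percent of the starting material charged)

| time / s | product / % | starting material / % |
|---|---|---|
| 10.0 | 0.9 | 91.5 |
| 30.0 | 0.6 | 81.4 |
| 60.0 | 4.0 | 73.7 |
| 80.0 | 7.5 | 68.6 |
| 120 | 12.6 | 62.1 |

larch run (percent of the starting material charged)

| time / min | product / % | starting material / % |
|---|---|---|
| 1.33 | 0 | 87.3 |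
| 3.00 | 0 | 84.9 |
| 5.00 | 2.0 | 83.7 |
| 6.00 | 3.4 | 84.8 |
| 8.00 | 6.7 | 80.0 |

(standard deviation of a reading: 1 percentage point)

1. the flask that comes out highest in amount of product, in percent of the starting material charged, or "all alike" when all lie within 1.5 percentage points (Monday's / Saturday's / Wednesday's / Tuesday's / all alike)
2. product at the end, in percent of the starting material charged, Monday's
3. product at the end, in percent of the starting material charged, Saturday's
4. product at the end, in percent of the starting material charged, Wednesday's
5. product at the end, in percent of the starting material charged, Tuesday's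

- the analysis behind the earlier runs scatters by 1 percentage point, standard deviation
- at the start none of the gas is in solution

Elm's last two readings give a product slope, and dividing its loading by that slope gives 4.31 min per product molecule per catalyst. Cedar's late readings, which scatter more for their size, give 15.8 min, longer at its 21 °C than elm's at 46 °C. Carrying that ratio on to 55 °C gives 2.70 min for Wednesday's: this is the lap time, loading over product slope (the turnover time). Product over loading then counts laps.

Ines holds the forecast: “the rate is roughly zero order in substrate”, so a lap keeps its length. It reads 5% for Monday's, 20% for Tuesday's, 47% for Saturday's and 80% for Wednesday's, the highest. That last number is what doubling rates every 10 degrees from elm gives. My straight count with the lap above gives 83.3%, a different figure from hers.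

Theo says a lap stretches as starting material thins. Elm's lap was read with 65.3% of it left, so each minute takes a fixed share of what remains, and the remainder falls exponentially. For Wednesday's, counting converted material as product, he gets 72.1%.

The flasks give 2.82% on Monday's, 19.4% on Tuesday's, 48.0% on Saturday's and 73.4% on Wednesday's, which is highest.

    starting material + free catalyst → catalyst intermediate A (k = 0.860 M⁻¹ s⁻¹, Ea = 48.0 kJ mol⁻¹)
    coupling partner + catalyst intermediate A → catalyst intermediate B (k = 2.90 M⁻¹ s⁻¹, Ea = 41.0 kJ mol⁻¹)
    catalyst intermediate B → released group + catalyst intermediate C (k = 0.00770 s⁻¹, Ea = 85.0 kJ mol⁻¹)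
    catalyst intermediate C ⇌ free catalyst + product (K = 0.00830 M, k = 0.0780 s⁻¹, Ea = 78.0 kJ mol⁻¹, ΔH = −23.0 kJ mol⁻¹)
    gas ⇌ coupling partner, rate k5*(csat - [coupling partner]) (kL = 0.110 s⁻¹)
    (constants at 25 °C)

Wednesday's made 4.89 laps, averaging 3.07 min against the reckoned 2.70 min, and Theo's figure stands nearer the flask than Ines's, but that does not prove his thinning: the same flask with free catalyst retaking no product reaches 95.7%, laps of 2.35 min, shorter than 2.70 min. Ines's view holds on Saturday's and Tuesday's, where her numbers sit beside the results. Wednesday's is held back partly by free catalyst retaking product and partly by the time given, since after 150 min it stands at 89.3%. Monday's falls short mainly because of the time given, since after 150 min it holds 57.7%. A neighbour of Wednesday's with 3.8 mol% free catalyst made 33.1% product, 8.71 laps averaging 1.72 min, shorter than 2.70 min.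

All runs were computed from invented constants; scatter was added.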